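The readings are simulated with made-up constants.

4 questions stand on the north-east charge and the west flask, and the runs so far answer them once one quantity is in hand.

| flask | starting material | partner | time |
|---|---|---|---|
| north-east | 0.600 M | 0.720 M |  |
| south | 0.600 M | 1.10 M |  |
| north-west | 0.900 M | 0.720 M |  |
| west | 1.80 M | 2.20 M | 22 min |

| run | time / min | [product] / M |
|---|---|---|
| north-east run | 4.4 | 0.109 |
| north-east run | 8.8 | 0.156 |
| north-east run | 13 | 0.190 |
| north-east run | 18 | 0.199 |
| north-east run | 22 | 0.219 |
| south run | 4.4 | 0.137 |
| south run | 8.8 | 0.221 |
| south run | 13 | 0.244 |
| south run | 18 | 0.252 |
| south run | 22 | 0.264 |
| north-west run | 4.4 | 0.131 |
| north-west run | 8.8 | 0.194 |
| north-west run | 13 | 0.216 |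
| north-west run | 18 | 0.235 |
| north-west run | 22 | 0.253 |

(scatter of a reading: 0.006 M)

- the exponent of [partner] in the starting rate at the charge of the north-east run (at the point where two percent of the starting material have become product)
- the exponent of [starting material] in the starting rate at the charge of the north-east run (at the point where two percent of the starting material have become product) (one fixed amount of product, the same in the runs compared)
- product in the west run at 22 min, as a share of the starting material charged
- which of these the readings show (the substrate pairs with itself / the product reacts on with the second partner / the substrate is lost by itself)

- Overall: starting material + partner -> product.
- Constant volume, constant temperature.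
- Readings of a species count what is bound in complexes too.
- "The second partner" is partner.
- An order is taken over about fifteen percent of the charge, up and down.

Begin with the main step by itself. Starting material, charged in the west flask at 1.80 M, less than the 2.20 M of partner, is the limiting reagent there, and it meets partner with rate proportional to c(starting material) times c(partner). The north-east mean rate up to the first reading, 0.0248 M/min, gives a constant of 0.0573 /M/min, and with it the west flask reaches 78.3% of its charge at 22 min.

The first readings test this. At 4.4 min the south run, on 1.53 times the partner of the north-east run, holds 1.26 times its product, so partner acts in the main step, and I take its starting exponent as 1. The north-west run, on 1.50 times the starting material of the north-east run, holds 1.20 times its product at that time, an exponent of 0.453, less than 1. A loss of substrate by itself and product reacting on both leave product in proportion to the charge of starting material, so the second process I take is pairing of starting material with itself, with the free form reacting.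

Solve both ends. With the starting material unpaired, the starting exponent in it is 1; with the dimer as its main form, c(free) follows the root of the charge and the exponent is 0.5. The reading of 0.453, taken at a fixed time and carrying its scatter, points to the lower end, and there I put the starting exponent, a little above 0.5. At that lower end the constant falls with the root of the charge to 0.0331 /M/min, and the estimate for the west flask falls to 65.0%.

The rest is the stall: the north-east run stands at 36.5% of its charge at 22 min, having gained 0.0290 M since 13 min. Without naming a step, the readings at that time scale with exponents of 0.356 in starting material and 0.441 in partner. Their sum, 0.797, is the power with which product at 22 min follows when both charges are raised by one factor, read from these runs: the reach exponent. My estimate for the west flask, with each charge raised by its own factor, is therefore 29.4%.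

The forecast gives 0.9, 0.85, 30.5% and the substrate pairs with itself, on this ground: “So the loss is second order in substrate: it pairs with itself.” It differs from my reckoning mainly in the substrate exponent.

    starting material + partner ⇌ product + by-product (0.1788 /M/min, 0.3234 /M/min)
    2 starting material ⇌ idle substrate dimer, settled at all times (4.120 /M)

The simulation gives 1.0 for partner, 0.62 for starting material, 30.6% for the west flask, and the substrate pairs with itself. For the west flask, a fit with the substrate lost by itself gives 35.6%, against 31.3% from the true steps. The west flask holds 3.00 times the north-east starting material and 3.06 times its partner. At the reach exponent of 0.797, the first of these factors turns the north-east reading of 0.219 M into 0.526 M, and the west flask makes 0.551 M of product at 22 min.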